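# Proposed synthesis of 3,4,5-tri-O-galloyl-(−)-quinic acid (18) by bromolactonisation of an enantiopure Diels–Alder acid

## The problem

The target 18 is (−)-quinic acid carrying 3,4,5-trihydroxybenzoyl (galloyl) esters on O3, O4 and O5, with the tertiary C1 hydroxyl and the C1 carboxyl free. Its only ring is a cyclohexane with the quaternary C1 (OH, CO2H) and the contiguous carbinols C3, C4 and C5; the carboxyl is cis to O5, O4 is trans to O5 and O3 is cis to O4, so one centre, once fixed, can control the others through the ring. The 1,3-cis relation of the carboxyl and O5 allows the two to be tied into a γ-lactone (a 6-oxabicyclo[3.2.1]octan-7-one), and halolactonisation of a 1-oxygenated cyclohex-3-ene-1-carboxylic acid gives exactly this lactone, with the halogen on C4 as the handle for a C3=C4 alkene. Such an acid is not mirror-symmetric: its alkene lies between C4 and C5, no plane through C1 maps the ring onto itself, and C1 is already a stereocentre. The lactonisation therefore cannot select between enantiotopic carbons; it can only pass the configuration of C1 on to C5 and C4, so absolute configuration has to be present in the acid beforehand. The rigid bicyclic lactone then leaves one open face for installing O3 and O4. The galloyl esters are the fragile part: nine free phenols oxidise readily in base or air, and aryl esters cleave or migrate under alkoxide or hydroxide. They must therefore be introduced last, in protected form, and unveiled under neutral conditions.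

## Retrosynthesis

**18 ⇒ 17.** Ten O–CH2Ph bonds are cut: nine aryl benzyl ethers and the benzyl ester of the C1 carboxyl. Silyl or acyl protection would need fluoride or base, which attack galloyl esters; benzyl groups fall together in one neutral hydrogenolysis. The forward step must leave the three aryl esters and the free tertiary hydroxyl alone.

**17 ⇒ 14 + 16 (16 ⇐ 15).** The three ester C–O bonds at O3, O4 and O5 are cut, giving benzyl quinate 14 and three equivalents of acid chloride 16, made from commercial acid 15. All three secondary hydroxyls carry the same acyl group, so no regiocontrol is needed. The forward reaction must acylate exhaustively, spare the hindered C1 hydroxyl, and outrun relactonisation of O5.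

**14 ⇒ 13.** The benzyl ester C–O bond is cut and the C5–O lactone bond and the C1 acetate are restored. Lactone 13 is the form in which the key step delivers the ring. One transesterification should protect the carboxyl as a hydrogenolysable ester and free O5 and O1 together.

**13 ⇒ 12.** The C3–O and C4–O bonds are cut. Syn-dihydroxylation is preferred to epoxide opening, which would give the wrong trans-3,4-diol. The rigid bicycle of 12 should direct the oxidant to the face away from the lactone bridge, which is the quinate configuration.

**12 ⇒ 11.** HBr is added back across C3=C4. The bromide on C4 is what the key step leaves behind, and its only possible elimination is towards C3.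

**11 ⇒ 10 (key disconnection).** The C5–O lactone bond and the C4–Br bond are cut, revealing acid 10. This removes one ring and two stereocentres and leaves a monocyclic acid with C1 as its only stereocentre. Because 10 is chiral, a chiral brominating catalyst would have nothing to desymmetrise and could at best resolve a racemate at the cost of half the material. The step is therefore asked only to relay C1 to C5 and C4 through the carboxylate tether and anti addition; 10 must arrive enantiopure.

**10 ⇒ 8 ⇒ 7.** The acetate C–O bond is cut, and then the acetal that masks the hydroxy acid 8 as spiro-dioxolanone 7. The acetate is a spectator chosen for the key step (see step 5).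

**7 ⇒ 5 + 6.** The C1–C6 and C2–C3 bonds are cut in a Diels–Alder sense, giving buta-1,3-diene 6 and the chiral 2-oxyacrylate equivalent 5. An achiral 2-acyloxyacrylate would give the same ring as a racemate and would force a resolution. In 5 the tert-butyl acetal shields one face of the alkene, so the cycloaddition should set C1.

**5 ⇒ 3 ⇒ 1 + 2.** The exocyclic alkene is traced to the methyl group of dioxolanone 3, the acetal of (R)-lactic acid 1 and pivalaldehyde 2. Chirality is bought from the lactic acid pool and stored at the acetal carbon while the original centre is destroyed.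

## Roads not taken

Alternative 1: The cut removes the C1–O and C4–O bonds together. Singlet oxygen would add across C1 and C4 of the 3-silyloxy diene ester A2, anti to the C5 silyloxy group, to give endoperoxide A1.
- Merits: two C–O bonds and the quaternary C1 form in one step; the cis relation of the C1 and C4 oxygens is guaranteed; the carboxyl needs no lactone detour. In these respects it is more direct than the chosen plan.
- Weak points: facial selectivity rests on a single allylic silyloxy group. Ene reaction at the C5 and C6 hydrogens and silyl transfer from the enol ether compete. A1 has a hydrogen on C4 next to the peroxide and should be prone to Kornblum–DeLaMare fragmentation. After O–O cleavage the C3 ketone must still be reduced to the axial alcohol. A2 must itself be made enantiopure.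
- Comparison: the chosen plan has more steps between ring formation and the tetraol. Against that, every centre after C1 is set by a rigid bicycle rather than by a conformationally mobile diene, and no intermediate is a peroxide.

Alternative 2: C1–C2 and C1–C6 are cut, making C1 an acyl-anion linchpin. Lithiated 1,3-dithiane A5 would be alkylated twice by the tri-O-benzyl diiodide A4 of the pentitol pool to close the ring as dithiane ketal A3.
- Merits: C3 and C5 come from the chiral pool without auxiliary or resolution, which is cheaper in chirality than the stoichiometric acetal of the chosen plan. C4 needs no control at that stage, because it is not a stereocentre while C1 is symmetric.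
- Weak points: both alkylations are SN2 reactions at primary iodides β to benzyloxy groups, where elimination competes. After the C1 carbonyl is unmasked from A3, a carboxyl equivalent must be added with the correct facial sense relative to the C4 oxygen, so the quaternary centre is set last under weak control. The benzyl ethers must then be exchanged for galloyl esters.
- Comparison: the chosen plan sets C1 first and lets it control the rest; this road sets C1 last.

Alternative 3: The C2–C3 bond is cut. Aldehyde A7, from the tartrate pool, would cyclise under a Lewis acid such as Me2AlCl in a type 2 carbonyl-ene reaction to homoallylic alcohol A6.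
- Merits: the ring closes by C–C bond formation; C4 and C5 are bought from the pool; the C1 methylene is a good precursor of the hydroxy acid by osmylation and oxidation.
- Weak points: the acetonide is trans-fused on the forming ring. The C3 hydroxyl must emerge axial and cis to O4, which the ene transition state does not obviously favour. C1 is again set late, by face selection on an exocyclic alkene with only remote bias. Oxidation of the primary alcohol beside three secondary ones needs further protection.
- Comparison: it shares the osmylation of the chosen plan but applies it where the substrate offers less bias. Its chiral-pool origin is its real advantage over a stoichiometric auxiliary.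

Key step: step 6

## Route

Remark: ring positions in the discussion use quinate numbering (C1 quaternary; C3, C4, C5 carbinol carbons). Systematic locants appear only in compound names. The C1 and C4 descriptors of 14, 17 and 18 are quoted in the form customary for quinic acid.

Step 1
Reactants: 1 (R)-lactic acid; 2 pivalaldehyde
Product: 3 (2R,5R)-2-tert-butyl-5-methyl-1,3-dioxolan-4-one
Conditions: p-TsOH (cat.), H2SO4 (cat.), pentane, reflux, Dean–Stark; crystallisation from pentane–Et2O at −78 °C
Reagents that add atoms: none
Why: Acid-catalysed acetalisation of the α-hydroxy acid with azeotropic removal of water; the acetal carbon C2 forms under equilibrating conditions in which the cis isomer (tert-butyl and methyl on the same face) should predominate and is purified by low-temperature crystallisation, so the lactic acid centre is copied onto C2 (self-regeneration of stereocentres).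

Step 2
Reactants: 3 (2R,5R)-2-tert-butyl-5-methyl-1,3-dioxolan-4-one
Product: 5 (2R)-2-tert-butyl-5-methylidene-1,3-dioxolan-4-one, via tertiary bromide 4 (not isolated)
Conditions: NBS, AIBN (cat.), CCl4 (or PhCF3), reflux; then Et3N, 0 °C to rt; distillation, storage cold over BHT
Reagents that add atoms: none
Why: Wohl–Ziegler-type radical bromination at the captodative C5–H gives tertiary bromide 4, and amine-induced dehydrobromination then gives the exocyclic alkene; C5 becomes trigonal while the acetal centre C2, now the only stereocentre, is not touched.

Step 3
Reactants: 5 (2R)-2-tert-butyl-5-methylidene-1,3-dioxolan-4-one; 6 buta-1,3-diene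
Product: 7 (2R,5S)-2-tert-butyl-1,3-dioxaspiro[4.5]dec-7-en-4-one
Conditions: 6 (excess), BHT (cat.), toluene, sealed tube, 90–110 °C
Reagents that add atoms: none
Why: Thermal Diels–Alder reaction of a captodative 2-oxyacrylate dienophile with an acyclic diene, a known behaviour of this dienophile; the diene bonds to C5 from the face opposite the tert-butyl group, which sets the spiro carbon (later C1) as S, and with unsubstituted butadiene neither regiochemistry nor endo/exo orientation can give further isomers.

Step 4
Reactants: 7 (2R,5S)-2-tert-butyl-1,3-dioxaspiro[4.5]dec-7-en-4-one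
Product: 8 (1S)-1-hydroxycyclohex-3-ene-1-carboxylic acid
Conditions: LiOH, THF–H2O, rt; then aq. HCl
Reagents that add atoms: lithium hydroxide, [Li+].[OH-]; water, O
Why: Saponification of the acyl acetal: hydroxide opens the lactone carbonyl and the hemiacetal collapses with loss of pivalaldehyde; the quaternary stereocentre has no α-hydrogen and cannot epimerise.

Step 5
Reactants: 8 (1S)-1-hydroxycyclohex-3-ene-1-carboxylic acid
Product: 10 (1S)-1-acetoxycyclohex-3-ene-1-carboxylic acid, via mixed acetic anhydride 9 (not isolated)
Conditions: Ac2O (3 equiv), DMAP (cat.), pyridine, rt; then H2O; aq. HCl work-up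
Reagents that add atoms: acetic anhydride, CC(=O)OC(C)=O; water, O
Why: DMAP-catalysed acetylation of the tertiary hydroxyl; the carboxyl passes through mixed anhydride 9 and is released by the aqueous quench. The acetate is needed in step 6 because a free α-hydroxy acid would suffer oxidative decarboxylation by NBS and a free tertiary hydroxyl could capture the bromonium ion at C4.

Step 6
Reactants: 10 (1S)-1-acetoxycyclohex-3-ene-1-carboxylic acid
Product: 11 (1S,4R,5R)-4-bromo-7-oxo-6-oxabicyclo[3.2.1]octan-1-yl acetate
Conditions: NBS, NaHCO3, THF–H2O, 0 °C to rt, dark
Reagents that add atoms: N-bromosuccinimide, O=C1CCC(=O)N1Br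
Why: Halolactonisation: NBS transfers Br+ reversibly to either face of the C4=C5 alkene of the carboxylate, and only the bromonium ion anti to the carboxylate can be opened intramolecularly. The carboxylate, axial in the reacting half-chair, attacks C5 from its own face in a 5-exo opening of the bromonium ring, closing the γ-lactone of the 6-oxabicyclo[3.2.1]octan-7-one and leaving bromine axial on C4 (trans-diaxial opening). The closest known reaction is the bromo- or iodolactonisation of cyclohex-3-ene-1-carboxylic acids, which is established for the racemic form of this very acid. C5 is set by the tether, since the oxygen can only arrive cis to the C1 carboxyl, and C4 by the anti addition, so both follow from the S configuration of C1 fixed in step 3; no catalyst control is needed, because the acid has no mirror plane and only the alkene carbon three bonds from the carboxyl carbon can close a five-membered ring. The selectivity needed is regiochemical (γ-lactone over the boat-like δ-lactone at C4) and chemoselective (lactone over bromohydrin, dibromide or acetate participation); the kinetic preference for the five-membered ring, the anionic carboxylate under bicarbonate buffering and the poor nucleophilicity of the acetate should secure it. The bromolactone is expected to be crystalline, which should offer a chance to raise its enantiomeric purity by recrystallisation.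

Step 7
Reactants: 11 (1S,4R,5R)-4-bromo-7-oxo-6-oxabicyclo[3.2.1]octan-1-yl acetate
Product: 12 (1S,5R)-7-oxo-6-oxabicyclo[3.2.1]oct-3-en-1-yl acetate
Conditions: DBU, toluene, 80 °C
Reagents that add atoms: none
Why: E2 dehydrobromination: the axial C4 bromide is antiperiplanar to the axial hydrogen on C3, whereas elimination towards C5 would need a bridgehead double bond (Bredt's rule) and lacks an antiperiplanar hydrogen; C1 and C5 are untouched.

Step 8
Reactants: 12 (1S,5R)-7-oxo-6-oxabicyclo[3.2.1]oct-3-en-1-yl acetate
Product: 13 (1S,3R,4R,5R)-3,4-dihydroxy-7-oxo-6-oxabicyclo[3.2.1]octan-1-yl acetate (1-O-acetylquinide)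
Conditions: OsO4 (cat.), NMO, acetone–H2O, rt
Reagents that add atoms: osmium tetroxide, O=[Os](=O)(=O)=O; N-methylmorpholine N-oxide, C[N+]1([O-])CCOCC1; water, O
Why: Catalytic syn-dihydroxylation ([3+2] addition of OsO4, reoxidation by NMO); the reagent adds to the face of C3=C4 opposite the two-atom lactone bridge, so O3 and O4 arrive cis to each other and trans to O5, which sets C3 and C4 of the target.

Step 9
Reactants: 13 (1S,3R,4R,5R)-3,4-dihydroxy-7-oxo-6-oxabicyclo[3.2.1]octan-1-yl acetate
Product: 14 benzyl (1S,3R,4S,5R)-1,3,4,5-tetrahydroxycyclohexane-1-carboxylate (benzyl quinate)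
Conditions: NaOCH2Ph (cat.), PhCH2OH, rt; then AcOH; chromatography
Reagents that add atoms: benzyl alcohol, OCc1ccccc1; sodium benzyloxide, [Na+].[O-]Cc1ccccc1
Why: Zemplén-type alkoxide transesterification: benzyloxide opens the strained γ-lactone to the benzyl ester and cleaves the tertiary acetate as benzyl acetate, the large excess of benzyl alcohol holding the equilibrium on the side of the open ester; no centre is epimerisable because C1 bears no hydrogen.

Step 10
Reactants: 15 3,4,5-tris(benzyloxy)benzoic acid
Product: 16 3,4,5-tris(benzyloxy)benzoyl chloride
Conditions: (COCl)2, DMF (cat.), CH2Cl2, 0 °C to rt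
Reagents that add atoms: oxalyl chloride, O=C(Cl)C(=O)Cl
Why: Standard conversion of an aromatic acid into its chloride through the chloroiminium (Vilsmeier-type) intermediate from DMF and oxalyl chloride; benzyl ethers are inert.

Step 11
Reactants: 14 benzyl quinate; 16 3,4,5-tris(benzyloxy)benzoyl chloride (first equivalent); 16 3,4,5-tris(benzyloxy)benzoyl chloride (second equivalent); 16 3,4,5-tris(benzyloxy)benzoyl chloride (third equivalent)
Product: 17 benzyl 3,4,5-tris-O-[3,4,5-tris(benzyloxy)benzoyl]quinate
Conditions: 16 (3.5–4 equiv in all), DMAP, pyridine–CH2Cl2, 0 °C to rt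
Reagents that add atoms: 3,4,5-tris(benzyloxy)benzoyl chloride (second equivalent of 16), ClC(=O)c1cc(OCc2ccccc2)c(OCc2ccccc2)c(OCc2ccccc2)c1; 3,4,5-tris(benzyloxy)benzoyl chloride (third equivalent of 16), O=C(Cl)c1cc(OCc2ccccc2)c(OCc2ccccc2)c(OCc2ccccc2)c1
Why: DMAP-catalysed acylation by an acid chloride (Einhorn/Steglich-type acyl transfer) in which one molecule of 16 is consumed at each of the three secondary hydroxyls O3, O4 and O5, so three equivalents enter the product; the tertiary C1 hydroxyl, hindered and deactivated by the adjacent ester, should remain free, and rapid acylation of O5 forestalls relactonisation.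

Step 12
Reactants: 17 benzyl 3,4,5-tris-O-[3,4,5-tris(benzyloxy)benzoyl]quinate
Product: 18 3,4,5-tri-O-galloyl-(−)-quinic acid
Conditions: H2 (1 atm), 10% Pd/C, THF–MeOH, rt; filtration and evaporation under argon
Reagents that add atoms: none
Why: Heterogeneous hydrogenolysis of the nine benzyl ethers and the benzyl ester under neutral conditions, which the aryl esters and the oxidation-prone pyrogallol units tolerate; with all three secondary hydroxyls acylated, neither acyl migration nor lactonisation can occur.

## Compound list

1 | (R)-lactic acid [(2R)-2-hydroxypropanoic acid] | C[C@@H](O)C(=O)O | starting material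
2 | pivalaldehyde (2,2-dimethylpropanal) | CC(C)(C)C=O | starting material
3 | (2R,5R)-2-tert-butyl-5-methyl-1,3-dioxolan-4-one (cis) | CC(C)(C)[C@H]1OC(=O)[C@@H](C)O1 | intermediate
4 | (2S,5S)-5-bromo-2-tert-butyl-5-methyl-1,3-dioxolan-4-one (bromine trans to tert-butyl; not isolated) | CC(C)(C)[C@H]1OC(=O)[C@](C)(Br)O1 | intermediate
5 | (2R)-2-tert-butyl-5-methylidene-1,3-dioxolan-4-one | CC(C)(C)[C@H]1OC(=O)C(=C)O1 | intermediate
6 | buta-1,3-diene | C=CC=C | starting material
7 | (2R,5S)-2-tert-butyl-1,3-dioxaspiro[4.5]dec-7-en-4-one | CC(C)(C)[C@H]1OC(=O)[C@]2(CC=CCC2)O1 | intermediate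
8 | (1S)-1-hydroxycyclohex-3-ene-1-carboxylic acid | O[C@]1(C(=O)O)CC=CCC1 | intermediate
9 | acetic (1S)-1-acetoxycyclohex-3-ene-1-carboxylic anhydride (not isolated) | CC(=O)O[C@]1(C(=O)OC(C)=O)CC=CCC1 | intermediate
10 | (1S)-1-acetoxycyclohex-3-ene-1-carboxylic acid | CC(=O)O[C@]1(C(=O)O)CC=CCC1 | intermediate
11 | (1S,4R,5R)-4-bromo-7-oxo-6-oxabicyclo[3.2.1]octan-1-yl acetate | O2[C@@H]1C[C@](OC(C)=O)(C2=O)CC[C@H]1Br | intermediate
12 | (1S,5R)-7-oxo-6-oxabicyclo[3.2.1]oct-3-en-1-yl acetate | O2[C@@H]1C[C@](OC(C)=O)(C2=O)CC=C1 | intermediate
13 | (1S,3R,4R,5R)-3,4-dihydroxy-7-oxo-6-oxabicyclo[3.2.1]octan-1-yl acetate (1-O-acetylquinide) | O2[C@@H]1C[C@](OC(C)=O)(C2=O)C[C@@H](O)[C@H]1O | intermediate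
14 | benzyl (1S,3R,4S,5R)-1,3,4,5-tetrahydroxycyclohexane-1-carboxylate (benzyl quinate) | O[C@@H]1C[C@](O)(C(=O)OCc2ccccc2)C[C@@H](O)[C@H]1O | intermediate
15 | 3,4,5-tris(benzyloxy)benzoic acid | OC(=O)c1cc(OCc2ccccc2)c(OCc2ccccc2)c(OCc2ccccc2)c1 | starting material
16 | 3,4,5-tris(benzyloxy)benzoyl chloride | ClC(=O)c1cc(OCc2ccccc2)c(OCc2ccccc2)c(OCc2ccccc2)c1 | intermediate
17 | benzyl 3,4,5-tris-O-[3,4,5-tris(benzyloxy)benzoyl]quinate (quinate configuration as in 14, C1 hydroxyl free) | O=C(O[C@@H]1C[C@](O)(C(=O)OCc2ccccc2)C[C@@H](OC(=O)c2cc(OCc3ccccc3)c(OCc3ccccc3)c(OCc3ccccc3)c2)[C@H]1OC(=O)c1cc(OCc2ccccc2)c(OCc2ccccc2)c(OCc2ccccc2)c1)c1cc(OCc2ccccc2)c(OCc2ccccc2)c(OCc2ccccc2)c1 | intermediate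
18 | 3,4,5-tri-O-galloyl-(−)-quinic acid [(1S,3R,4S,5R)-1-hydroxy-3,4,5-tris(3,4,5-trihydroxybenzoyloxy)cyclohexane-1-carboxylic acid] | O=C(O[C@@H]1C[C@](O)(C(=O)O)C[C@@H](OC(=O)c2cc(O)c(O)c(O)c2)[C@H]1OC(=O)c1cc(O)c(O)c(O)c1)c1cc(O)c(O)c(O)c1 | target

## Step count and least certain steps

Total: 12 steps. Longest linear sequence: 11 steps (steps 1–9, 11, 12, from 1). Step 10 is a one-step side branch from 15.

**Step 6 (key step).** The bromonium ion may be captured by water (bromohydrin) or by the acetate carbonyl, or NBS may degrade the substrate oxidatively; each lowers the lactone yield. The step relays configuration and creates none, so any shortfall in enantiopurity from step 3 passes through unchanged.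
Fallback, from 10 to 12: phenylselenolactonisation with PhSeCl and pyridine in CH2Cl2 at −78 °C closes the same C5–O bond and γ-lactone and places selenium on C4. This gives (1S,4R,5R)-7-oxo-4-(phenylselanyl)-6-oxabicyclo[3.2.1]octan-1-yl acetate F1. Oxidation with H2O2 in THF gives the selenoxide F2. Its syn-elimination can only go towards C3, since C5 is a bridgehead, and gives 12. The fallback rejoins the route at 12 and also replaces step 7.

**Step 3.** The parent diene is sluggish, so polymerisation of the captodative alkene 5 may outpace cycloaddition. Shielding by the tert-butyl group may also be incomplete, which would erode the configuration of C1 on which all later centres depend.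
Fallback, from 6 to 8: a thermal Diels–Alder reaction of 6 with methyl 2-acetoxyacrylate F3 (hydroquinone, sealed vessel) gives racemic methyl 1-acetoxycyclohex-3-ene-1-carboxylate F4. Saponification with aqueous NaOH gives racemic 1-hydroxycyclohex-3-ene-1-carboxylic acid F5. This is resolved by crystallisation of its diastereomeric salts with (R)-1-phenylethylamine. The salt of the S acid, (R)-1-phenylethylammonium (1S)-1-hydroxycyclohex-3-ene-1-carboxylate F6, is taken from crystals or mother liquor as the case may be and acidified to give 8. Half of the material is lost, but steps 1, 2 and 4 are not needed.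

**Step 9.** The open ester and the lactone are in equilibrium. Transesterification may stop short, or 14 may relactonise during neutralisation and removal of benzyl alcohol.
Fallback, from 13 to 14: saponification of lactone and acetate with aqueous KOH and acidification on an ion-exchange resin gives (−)-quinic acid F7. Alkylation of its caesium carboxylate with benzyl bromide (Cs2CO3, DMF) gives 14.

**Step 11.** Acylation may stall at the third, most hindered hydroxyl. A still-free C5 hydroxyl could then lactonise onto the benzyl ester, or forcing conditions could begin to acylate the C1 hydroxyl.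
Fallback, from 13 to 18: hydrolysis to (−)-quinic acid F7 as above, then esterification with diphenyldiazomethane, gives diphenylmethyl quinate F8. Its bulky ester resists lactonisation and screens the C1 hydroxyl. Acylation with 16 (DMAP, pyridine) gives the diphenylmethyl triester F9. Hydrogenolysis (H2, Pd/C) removes the diphenylmethyl ester together with the benzyl ethers and gives 18.

## Further compounds

F1 | step 6 | (1S,4R,5R)-7-oxo-4-(phenylselanyl)-6-oxabicyclo[3.2.1]octan-1-yl acetate | O2[C@@H]1C[C@](OC(C)=O)(C2=O)CC[C@H]1[Se]c1ccccc1
F2 | step 6 | (1S,4R,5R)-7-oxo-4-(phenylseleninyl)-6-oxabicyclo[3.2.1]octan-1-yl acetate (selenoxide, mixture at selenium, not isolated) | O2[C@@H]1C[C@](OC(C)=O)(C2=O)CC[C@H]1[Se](=O)c1ccccc1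
F3 | step 3 | methyl 2-acetoxyacrylate | C=C(OC(C)=O)C(=O)OC
F4 | step 3 | methyl 1-acetoxycyclohex-3-ene-1-carboxylate (racemic) | COC(=O)C1(OC(C)=O)CC=CCC1
F5 | step 3 | 1-hydroxycyclohex-3-ene-1-carboxylic acid (racemic) | OC1(C(=O)O)CC=CCC1
F6 | step 3 | (R)-1-phenylethylammonium (1S)-1-hydroxycyclohex-3-ene-1-carboxylate | O[C@]1(C(=O)[O-])CC=CCC1.C[C@@H]([NH3+])c1ccccc1
F7 | step 9 | (−)-quinic acid [(1S,3R,4S,5R)-1,3,4,5-tetrahydroxycyclohexane-1-carboxylic acid] | O[C@@H]1C[C@](O)(C(=O)O)C[C@@H](O)[C@H]1O
F8 | step 11 | diphenylmethyl quinate | O[C@@H]1C[C@](O)(C(=O)OC(c2ccccc2)c2ccccc2)C[C@@H](O)[C@H]1O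
F9 | step 11 | diphenylmethyl 3,4,5-tris-O-[3,4,5-tris(benzyloxy)benzoyl]quinate | O=C(O[C@@H]1C[C@](O)(C(=O)OC(c2ccccc2)c2ccccc2)C[C@@H](OC(=O)c2cc(OCc3ccccc3)c(OCc3ccccc3)c(OCc3ccccc3)c2)[C@H]1OC(=O)c1cc(OCc2ccccc2)c(OCc2ccccc2)c(OCc2ccccc2)c1)c1cc(OCc2ccccc2)c(OCc2ccccc2)c(OCc2ccccc2)c1
A1 | alternative 1 | benzyl 8-(tert-butyldimethylsilyloxy)-5-(trimethylsilyloxy)-2,3-dioxabicyclo[2.2.2]oct-5-ene-1-carboxylate (endoperoxide across quinate C1 and C4, anti to the C5 silyloxy group) | CC(C)(C)[Si](C)(C)O[C@@H]1C[C@]2(OO[C@@H]1C(O[Si](C)(C)C)=C2)C(=O)OCc1ccccc1
A2 | alternative 1 | benzyl (5R)-5-(tert-butyldimethylsilyloxy)-3-(trimethylsilyloxy)cyclohexa-1,3-diene-1-carboxylate | CC(C)(C)[Si](C)(C)O[C@@H]1CC(C(=O)OCc2ccccc2)=CC(O[Si](C)(C)C)=C1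
A3 | alternative 2 | 3,4,5-tris(benzyloxy)cyclohexanone 1,3-dithiane ketal (quinate numbering, 3R,5R) | c1ccccc1CO[C@@H]1CC2(SCCCS2)C[C@@H](OCc2ccccc2)C1OCc1ccccc1
A4 | alternative 2 | 2,3,4-tri-O-benzyl-1,5-dideoxy-1,5-diiodo-D-arabinitol | IC[C@@H](OCc1ccccc1)C(OCc1ccccc1)[C@H](OCc1ccccc1)CI
A5 | alternative 2 | 1,3-dithiane | C1CSCSC1
A6 | alternative 3 | 4,5-O-isopropylidene-1-methylidenecyclohexane-3,4,5-triol with axial C3 hydroxyl (quinate numbering, 3R,4R,5R) | CC1(C)O[C@@H]2CC(=C)C[C@@H](O)[C@H]2O1
A7 | alternative 3 | (4S,5R)-2,2-dimethyl-5-(2-methylprop-2-en-1-yl)-1,3-dioxolane-4-carbaldehyde | CC1(C)O[C@H](CC(C)=C)[C@@H](C=O)O1
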